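## Structural features

The target is an isoflavone: a benzene ring (ring A) fused through C4a–C8a to a 4-pyranone (ring C), with a 3,4-dihydroxyphenyl ring (ring B) joined by a single bond to C3. Ring A has no hydrogen left: C5 carries OH, C6 the chain CH2–CH(OH)–C(CH3)=CH2, C7 OH, C8 a prenyl group, C8a the ring oxygen O1 and C4a the C4 carbonyl. The only stereocentre is C2'' of the C6 chain (R), a secondary allylic carbinol between the benzylic CH2 and the isopropenyl group; it has no stereogenic neighbour, so only absolute configuration has to be secured. Fragile sites are the isopropenyl carbinol (ionisation or cyclisation onto the C5 or C7 oxygen in acid), the prenyl group ortho to the C7 hydroxyl (acid-induced chroman formation), the catechol of ring B (oxidation in base and air) and C2 of the pyranone (opening by hard nucleophiles). The real difficulty is regiochemical: two different allylic chains must sit on C6 and C8 and the acyl carbon on C4a of a phloroglucinol core, while the three oxygens end as two hydroxyls and one ring oxygen; stepwise substitution of a symmetrical triol cannot tell these positions apart. The key step uses the strict alternation C4a–C5(O)–C6–C7(O)–C8–C8a(O) around ring A. It builds the ring from a four-carbon unit (C8a, C6, C5, C4a, carrying the C6 chain and the C5 oxygen) and a two-carbon unit (C7, C8, carrying the C7 oxygen and the prenyl group), so every substituent arrives on the atom that bears it.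

## Logic of the disconnections

32 from 31: the four O–Si bonds (C7–O, C3'–O, C4'–O, C2''–O) are cut last. All acid- and oxidation-sensitive hydroxyls then appear in one fluoride operation, and neither the catechol nor the allylic carbinol is ever free earlier. The forward step must cleave a hindered aryl silyl ether and a secondary alkyl silyl ether without exposing the chromone to strong base, hence buffered fluoride.

31 from 30: the O–CH3 bond at C5 is cut. A methyl ether is the smallest group that survives the organolithium chemistry, and it sits peri to the C4 carbonyl, where chelation makes it the one ether a mild magnesium Lewis acid can remove. This keeps the C5 oxygen distinct from the C7 oxygen and O1 throughout. The forward step must spare the prenyl group and the allylic silyl ether.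

30 from 28: the O1–C2 and C2–C3 bonds are cut, removing C2 as a one-carbon unit. Ring C is reduced to a benzyl aryl ketone with a free ortho hydroxyl. The forward step needs aminomethylenation of the benzylic CH2 and ring closure through the single free phenol.

28 from 21 and 26: the C4–C4a bond is cut, which divides the molecule into a ring A half and a ring B half. C4a is made the nucleophile (aryllithium) and the arylacetyl unit the electrophile, so that no Lewis or Brønsted acid meets the o-prenylphenol or the allylic silyl ether. The forward step demands halogen–lithium exchange next to a phenoxide and addition that is faster than proton transfer from the acidic CH2 of 26.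

21 from 20: the C4a–Br bond is cut. The only unsubstituted ring carbon is also the most electron-rich one, so the halogen handle needs no directing group. The bromination must be faster on the arene than on the two side-chain alkenes.

20 from 10 and 15: the C8a–C8, C7–C6 and C8a–C4a bonds are cut (in the forward sense the four-membered ring of 10 is sacrificed). A pentasubstituted phenol with three differently masked oxygens becomes a small-ring ketone that carries the stereocentre and an alkyne that carries the prenyl group. The forward step requires thermal opening of a donor-substituted cyclobutenone, a regiospecific ketene–alkyne [2+2] addition and tolerance of three C=C bonds.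

10 from 9 and ketene: the two ring bonds made in a [2+2] cycloaddition are cut (future C8a–C6 and C5–C4a atoms). The cyclobutenone becomes an open-chain alkoxyalkyne plus a two-carbon reagent. The demand is that the alkyl-bearing alkyne carbon bonds to the ketene carbonyl carbon.

9 from 6 and 7: the C(sp3)–C(sp) bond between the future benzylic carbon and the alkyne is cut, so the stereocentre comes from the chiral pool with its C–O bond intact. The electrophilic carbon is β to a silyloxy group and β-branched, a position where an iodide would react sluggishly; a triflate is therefore used.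

6 back to 1 through 4, 3 and 2: only functional-group bonds are cut (O–S and O–Si, the acetal, the C=C bond by dehydration, two C–CH3 bonds by Grignard addition). The ester carbon of 1 becomes the isopropenyl carbon and the CH2O carbon becomes the benzylic carbon; the configured C–O bond is never broken.

15 from 12 and then 11: the O–Si and C(sp)–O bonds are cut (oxidation of an acetylide and silylation), then the C–C bond between the prenyl CH2 and ethyne. Two steps from a commodity bromide.

26 from 24 and then 22: the amide C–N bond and the aryl O–Si bonds are cut. Silyl ethers are chosen for ring B so that they fall in the same final step as the other silyl groups.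

## Other disconnections considered

Alternative 1: The cut is made inside the C6 side chain. The isopropenyl carbinol is traced to the epoxy alcohol (2R,3R)-epoxide A2, and this to the achiral allylic alcohol 6-[(E)-4-hydroxy-3-methylbut-2-enyl]-8-prenyl-5,7,3',4'-tetrakis(methoxymethoxy)isoflavone A1.
- Forward key step: Ti(OiPr)4, D-(−)-diethyl tartrate and t-BuOOH should epoxidise only the allylic-alcohol alkene of A1, forming both C–O bonds of the oxirane in A2. Activation of the primary hydroxyl and reductive opening with Zn would then transpose the system to CH2=C(CH3)–CH(OH)–.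
- In favour: the stereocentre is set by a catalyst on a substrate class, (E)-2-methylalk-2-enols, for which this epoxidation is among its most dependable uses. The hydroxyl directs the reagent away from the prenyl alkene. The sense of induction (D-tartrate to 2R,3R, hence R at C2'') can be predicted with confidence.
- Against: ring A is left unsolved. A1 must already carry two different allyl groups at C6 and C8, and an oxidised C6 chain cannot be made from a prenyl group without touching the C8 prenyl group. Three operations are spent on one stereocentre. A Lewis-acidic titanium centre near an epoxide flanked by two aryl ethers invites intramolecular opening. The closing acetal removal needs acid while the isopropenyl carbinol and the o-prenylphenol are exposed.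
- Comparison: on stereocontrol the alternative equals the chosen plan in reliability and is better in flexibility, since either enantiomer follows from the choice of tartrate. Its single key step is also the better-precedented one. On structure it offers nothing for the regiochemical problem that the chosen plan solves, and on step economy it adds three late steps to a ring A synthesis still to be found.

Alternative 2: The cut is at C7–C8 and C5–C6, so ring A is grown last on a pyranone that already holds rings B and C. The pieces are methyl 5-[3,4-bis(methoxymethoxy)phenyl]-2-(4-methylpent-3-enyl)-4-oxo-4H-pyran-3-carboxylate A3 and methyl (R)-4-(tert-butyldimethylsilyloxy)-5-methylhex-5-enoate A4. The product is the 5,7-dihydroxyisoflavone A5.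
- Forward key step: excess LiN(iPr)2 should form the vinylogous enolate at the CH2 next to the pyranone in A3. Acylation by A4 would make C8–C7, a second deprotonation between the new carbonyl and the side chain would let that carbon attack the ring ester (C6–C5), and enolisation would aromatise ring A.
- In favour: it is convergent, every ring A substituent is placed by the open-chain partners, and the 5,7-diol appears free at once. No ether cleavage and no later pyranone construction are needed.
- Against: the base meets many acidic sites (the α-CH2 of A4, the pyranone C–H, allylic positions) and an electrophilic pyranone that amide bases can open. Acylation of a vinylogous enolate by a simple enolisable methyl ester is prone to proton transfer. A3 is itself a trisubstituted pyranone that would need several steps. The acetal groups on ring B again demand acid at the end.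
- Comparison: in positional control the two plans are equal, and the stereocentre comes from the same kind of chiral-pool fragment. After the key step the alternative is better in step economy, because only deprotection remains. Mechanistically it is a sequence of competing ionic condensations, less predictable than a pericyclic cascade whose connectivity is fixed by orbital polarisation.

Alternative 3: The cut is at O1–C8a and C4–C4a. Ring A serves as an aryne generated from 3-[(R)-2-(tert-butyldimethylsilyloxy)-3-methylbut-3-enyl]-2,4-bis(methoxymethoxy)-5-(3-methylbut-2-enyl)-6-(trimethylsilyl)phenyl trifluoromethanesulfonate A6. Methyl 2-[3,4-bis(methoxymethoxy)phenyl]-3-oxopropanoate A7 brings ring B with C2, C3 and C4. The product is the fully protected isoflavone A8.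
- Forward key step: CsF should release the C4a–C8a aryne from A6. The enolate oxygen of A7 would add to C8a and the C4a anion would attack the ester, closing ring C.
- In favour: ring C and ring B are attached in one nearly neutral operation. The regiochemistry is predictable: the nucleophile adds to the aryne carbon remote from the C5 alkoxy group and the carbanion forms next to it. Only deprotection follows.
- Against: the problem of ring A is moved, not solved. A6 is a hexasubstituted arene with adjacent silyl and triflate groups wedged between a prenyl group and an acetal, and would itself have to be made from a phenol such as 20 in about three further steps. 1,3-Dicarbonyl compounds usually attack arynes through carbon (arylation or insertion into a C–C bond), so O-attack is uncertain. An aryne next to a prenyl group can be lost by an intramolecular ene reaction. Fluoride must spare the silyl ether, and acid is needed at the end.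
- Comparison: structurally this is an alternative to steps 10, 13 and 14 of the chosen route, not to its key step, and the two could be combined. After its key step it is better in step count. Once the preparation of A6 is counted it is at best equal, and its polar mechanism is the more speculative.

Key step: step 9

Remark on the chemistry: the configured C–O bond of 1 is never broken; the descriptor of that carbon reads S in 3–6 and R elsewhere only because CIP priorities change. Ketene is used as a gas stream from a ketene generator, and organometallic steps are quenched with water.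

## Route

Step 1
Reactants: 1 methyl (R)-2,2-dimethyl-1,3-dioxolane-4-carboxylate
Product: 2 2-[(4R)-2,2-dimethyl-1,3-dioxolan-4-yl]propan-2-ol
Conditions: MeMgBr (3 equiv), THF, 0 °C → rt
Reagents that add atoms: methylmagnesium bromide, C[Mg]Br
Why: Double Grignard addition to the ester gives the tertiary carbinol; addition is much faster than enolisation of the α-alkoxy ester, so the stereocentre is retained.

Step 2
Reactants: 2 2-[(4R)-2,2-dimethyl-1,3-dioxolan-4-yl]propan-2-ol
Product: 3 (4S)-2,2-dimethyl-4-(prop-1-en-2-yl)-1,3-dioxolane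
Conditions: SOCl2 (1.3 equiv), pyridine, CH2Cl2, −10 → 0 °C
Reagents that add atoms: none
Why: Dehydration of the tertiary carbinol through its chlorosulfite (E2 with pyridine); the six methyl hydrogens are removed in preference to the single hindered ring C–H next to oxygen, the usual outcome for hydroxyisopropyl groups on cyclic ethers. The stereocentre is untouched.

Step 3
Reactants: 3 (4S)-2,2-dimethyl-4-(prop-1-en-2-yl)-1,3-dioxolane
Product: 4 (2S)-3-methylbut-3-ene-1,2-diol
Conditions: AcOH–H2O (4:1), rt; toluene azeotrope
Reagents that add atoms: none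
Why: Acid-catalysed acetal hydrolysis under conditions too mild to ionise the allylic carbinol.

Step 4
Reactants: 4 (2S)-3-methylbut-3-ene-1,2-diol
Product: 6 (2S)-2-(tert-butyldimethylsilyloxy)-3-methylbut-3-en-1-yl trifluoromethanesulfonate, via hydroxy triflate 5 (not isolated)
Conditions: Tf2O (1.05 equiv), 2,6-lutidine (3 equiv), CH2Cl2, −78 °C; then TBSOTf (1.2 equiv), −78 → −40 °C; used crude
Reagents that add atoms: trifluoromethanesulfonic anhydride, FC(F)(F)S(=O)(=O)OS(=O)(=O)C(F)(F)F; tert-butyldimethylsilyl trifluoromethanesulfonate, CC(C)(C)[Si](C)(C)OS(=O)(=O)C(F)(F)F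
Why: One-flask selective sulfonylation of the primary hydroxyl at −78 °C followed by silylation of the secondary one, a known way to turn a 1,2-diol into a β-silyloxy primary triflate. No bond to the stereocentre is broken.

Step 5
Reactants: 6 (2S)-2-(tert-butyldimethylsilyloxy)-3-methylbut-3-en-1-yl trifluoromethanesulfonate; 7 2-chloro-1,1-dimethoxyethane (chloroacetaldehyde dimethyl acetal)
Product: 9 tert-butyl{[(3R)-6-methoxy-2-methylhex-1-en-5-yn-3-yl]oxy}dimethylsilane, via lithium methoxyacetylide 8 (not isolated)
Conditions: 7 (2.2 equiv), LiNEt2 (6.6 equiv, from Et2NH and n-BuLi), THF, 0 °C; then 6, THF–DMPU, −78 → −30 °C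
Reagents that add atoms: none
Why: SN2 alkylation of a lithium alkoxyacetylide (formed from the chloroacetal by two eliminations and deprotonation) with a primary triflate. The triflate offsets the retarding β-silyloxy group and β-branching, and at low temperature the anionic acetylide should outrun the neutral Et2NH. Configuration is retained.

Step 6
Reactants: 9 tert-butyl{[(3R)-6-methoxy-2-methylhex-1-en-5-yn-3-yl]oxy}dimethylsilane
Product: 10 2-[(2R)-2-(tert-butyldimethylsilyloxy)-3-methylbut-3-enyl]-3-methoxycyclobut-2-en-1-one
Conditions: ketene (gas, excess), CH2Cl2, 0 °C → rt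
Reagents that add atoms: ketene, C=C=O
Why: [2+2] cycloaddition of ketene with an electron-rich alkoxyalkyne, the standard route to 3-alkoxycyclobutenones; the alkyl-bearing alkyne carbon attacks the ketene carbonyl carbon, which places OMe at C3 and the chain at C2.

Step 7
Reactants: 11 1-bromo-3-methylbut-2-ene (prenyl bromide)
Product: 12 5-methylhex-4-en-1-yne
Conditions: HC≡CMgBr (1.5 equiv), CuCl (5 mol %), THF, 0 °C → rt; distillation
Reagents that add atoms: ethynylmagnesium bromide, C#C[Mg]Br
Why: CuCl-catalysed coupling of an alkynyl Grignard reagent with an allylic bromide; bond formation at the unhindered primary terminus gives the skipped enyne, and any branched isomer is removed by distillation.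

Step 8
Reactants: 12 5-methylhex-4-en-1-yne
Product: 15 5-methyl-1-(triisopropylsilyloxy)hex-4-en-1-yne, via lithium acetylide 13 (not isolated), via lithium ynolate 14 (not isolated)
Conditions: n-BuLi (1.0 equiv), THF, −78 °C; t-BuOOLi (from t-BuOOH and LiN(SiMe3)2), −78 → 0 °C; TIPSOTf (1.1 equiv), −78 °C
Reagents that add atoms: tert-butyl hydroperoxide, CC(C)(C)OO; triisopropylsilyl trifluoromethanesulfonate, CC(C)[Si](C(C)C)(C(C)C)OS(=O)(=O)C(F)(F)F
Why: Oxygen transfer from lithium tert-butyl peroxide to the lithium acetylide gives the ynolate, which the bulky silyl triflate traps on oxygen; a known one-flask conversion of terminal alkynes into triisopropylsiloxyalkynes.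

Step 9
Reactants: 10 2-[(2R)-2-(tert-butyldimethylsilyloxy)-3-methylbut-3-enyl]-3-methoxycyclobut-2-en-1-one; 15 5-methyl-1-(triisopropylsilyloxy)hex-4-en-1-yne
Product: 20 4-[(2R)-2-(tert-butyldimethylsilyloxy)-3-methylbut-3-enyl]-5-methoxy-2-(3-methylbut-2-enyl)-3-(triisopropylsilyloxy)phenol, via vinylketene 16 (not isolated), via vinylcyclobutenone 17 (not isolated), via dienylketene 18 (not isolated), via cyclohexadienone 19 (not isolated)
Conditions: 15 (1.5 equiv), toluene (0.5 M), 110–130 °C, sealed tube, argon
Reagents that add atoms: none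
Why: Danheiser benzannulation of a cyclobutenone with a siloxyalkyne, a known aromatic annulation that normally gives resorcinol monosilyl ethers and is used here with a 3-alkoxy partner. Thermal 4π electrocyclic opening of 10 gives vinylketene 16; the nucleophilic, prenyl-bearing carbon of 15 attacks the ketene carbonyl carbon in a regiospecific [2+2] cycloaddition to give 17 (C8a–C8 and C6–C7 bonds). A second 4π opening gives dienylketene 18, and ring A closes by thermal disrotatory 6π electrocyclisation (C8a–C4a bond) to dienone 19, which tautomerises to phenol 20. No stereocentre is created: the quaternary carbon of 17 is transient, and the (R)-silyloxy carbon is a spectator outside the reacting π system. The step needs regiocontrol in the [2+2] event, which the O-silyl polarisation of the alkyne supplies, and chemoselectivity for the ketene over three C=C bonds, which the far higher nucleophilicity of the ynol silyl ether supplies. The excess of 15 keeps the concentration of 16 low, so that it should neither acylate 20 nor add to the tethered isopropenyl group. The three oxygens leave the step as free OH (future O1), silyl ether (C7) and methyl ether (C5), which leaves one site each for the later acylation and pyranone closure.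

Step 10
Reactants: 20 4-[(2R)-2-(tert-butyldimethylsilyloxy)-3-methylbut-3-enyl]-5-methoxy-2-(3-methylbut-2-enyl)-3-(triisopropylsilyloxy)phenol
Product: 21 2-bromo-4-[(2R)-2-(tert-butyldimethylsilyloxy)-3-methylbut-3-enyl]-3-methoxy-6-(3-methylbut-2-enyl)-5-(triisopropylsilyloxy)phenol
Conditions: NBS (1.0 equiv), CH2Cl2, −78 °C, dark
Reagents that add atoms: N-bromosuccinimide, O=C1CCC(=O)N1Br
Why: Electrophilic aromatic bromination at C4a, the only unsubstituted ring carbon, which is activated by the ortho hydroxyl, ortho methoxy and para silyloxy groups and should react far faster at −78 °C than the side-chain alkenes.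

Step 11
Reactants: 22 3,4-dihydroxyphenylacetic acid
Product: 24 [3,4-bis(tert-butyldimethylsilyloxy)phenyl]acetic acid, via silyl ester 23 (not isolated)
Conditions: TBSCl (3.5 equiv), imidazole (7 equiv), DMF, rt; then AcOH–H2O–THF, rt
Reagents that add atoms: tert-butyldimethylsilyl chloride, CC(C)(C)[Si](C)(C)Cl
Why: Exhaustive silylation followed by selective hydrolysis of the labile silyl ester; the aryl silyl ethers survive aqueous acetic acid.

Step 12
Reactants: 24 [3,4-bis(tert-butyldimethylsilyloxy)phenyl]acetic acid
Product: 26 2-[3,4-bis(tert-butyldimethylsilyloxy)phenyl]-N-methoxy-N-methylacetamide, via acyl imidazolide 25 (not isolated)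
Conditions: CDI (1.1 equiv), CH2Cl2, rt; then MeNHOMe·HCl (1.3 equiv), rt
Reagents that add atoms: N,O-dimethylhydroxylamine hydrochloride, CNOC.Cl
Why: Amide formation through the acyl imidazolide gives the Weinreb amide needed for a single, chelation-arrested addition.

Step 13
Reactants: 21 2-bromo-4-[(2R)-2-(tert-butyldimethylsilyloxy)-3-methylbut-3-enyl]-3-methoxy-6-(3-methylbut-2-enyl)-5-(triisopropylsilyloxy)phenol; 26 2-[3,4-bis(tert-butyldimethylsilyloxy)phenyl]-N-methoxy-N-methylacetamide
Product: 28 2-[3,4-bis(tert-butyldimethylsilyloxy)phenyl]-1-{2-hydroxy-6-methoxy-5-[(2R)-2-(tert-butyldimethylsilyloxy)-3-methylbut-3-enyl]-3-(3-methylbut-2-enyl)-4-(triisopropylsilyloxy)phenyl}ethan-1-one, via ortho-lithiated lithium phenoxide 27 (not isolated)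
Conditions: MeLi (1.0 equiv), THF, −78 °C; t-BuLi (2.1 equiv), −78 °C; 26 (1.5 equiv), −78 → −20 °C
Reagents that add atoms: none
Why: Bromine–lithium exchange on the lithium phenoxide gives an ortho-lithiated phenoxide that adds once to the Weinreb amide (stable chelated tetrahedral intermediate), forming C4–C4a without any Lewis or Brønsted acid. No silyloxy group is ortho to the carbanion, so a retro-Brook shift is excluded.

Step 14
Reactants: 28 2-[3,4-bis(tert-butyldimethylsilyloxy)phenyl]-1-{2-hydroxy-6-methoxy-5-[(2R)-2-(tert-butyldimethylsilyloxy)-3-methylbut-3-enyl]-3-(3-methylbut-2-enyl)-4-(triisopropylsilyloxy)phenyl}ethan-1-one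
Product: 30 3-[3,4-bis(tert-butyldimethylsilyloxy)phenyl]-6-[(2R)-2-(tert-butyldimethylsilyloxy)-3-methylbut-3-enyl]-5-methoxy-8-(3-methylbut-2-enyl)-7-(triisopropylsilyloxy)-4H-chromen-4-one, via enaminone 29 (not isolated)
Conditions: Me2NCH(OMe)2 (3 equiv), toluene, 90 °C
Reagents that add atoms: N,N-dimethylformamide dimethyl acetal, COC(OC)N(C)C
Why: Aminomethylenation of the activated benzylic CH2 gives enaminone 29, and the neighbouring C8a hydroxyl adds and expels Me2NH to close ring C; this is the standard deoxybenzoin route to isoflavones and runs under neutral to basic conditions.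

Step 15
Reactants: 30 3-[3,4-bis(tert-butyldimethylsilyloxy)phenyl]-6-[(2R)-2-(tert-butyldimethylsilyloxy)-3-methylbut-3-enyl]-5-methoxy-8-(3-methylbut-2-enyl)-7-(triisopropylsilyloxy)-4H-chromen-4-one
Product: 31 3-[3,4-bis(tert-butyldimethylsilyloxy)phenyl]-6-[(2R)-2-(tert-butyldimethylsilyloxy)-3-methylbut-3-enyl]-5-hydroxy-8-(3-methylbut-2-enyl)-7-(triisopropylsilyloxy)-4H-chromen-4-one
Conditions: MgI2·OEt2 (4 equiv), THF, 50–65 °C
Reagents that add atoms: none
Why: Chelation-controlled ether cleavage: magnesium bridges the C4 carbonyl and the peri C5 oxygen and iodide removes the methyl group by SN2. This is the only methyl ether in the molecule, and the mild Lewis acid is known to tolerate prenyl groups.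

Step 16
Reactants: 31 3-[3,4-bis(tert-butyldimethylsilyloxy)phenyl]-6-[(2R)-2-(tert-butyldimethylsilyloxy)-3-methylbut-3-enyl]-5-hydroxy-8-(3-methylbut-2-enyl)-7-(triisopropylsilyloxy)-4H-chromen-4-one
Product: 32 3-(3,4-dihydroxyphenyl)-5,7-dihydroxy-6-[(2R)-2-hydroxy-3-methylbut-3-enyl]-8-(3-methylbut-2-enyl)-4H-chromen-4-one (CNP0305771.1)
Conditions: Bu4NF (6 equiv), AcOH (6 equiv), THF, 0 °C → rt, argon
Reagents that add atoms: none
Why: Fluoride-induced cleavage of all four silyl ethers in one operation; the acetic acid buffer keeps the phenoxides protonated, which protects the catechol from aerial oxidation and the pyranone from base. The stereocentre is not involved.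

## Compound list

1 | methyl (R)-2,2-dimethyl-1,3-dioxolane-4-carboxylate | COC(=O)[C@H]1COC(C)(C)O1 | starting material
2 | 2-[(4R)-2,2-dimethyl-1,3-dioxolan-4-yl]propan-2-ol | CC(C)(O)[C@H]1COC(C)(C)O1 | intermediate
3 | (4S)-2,2-dimethyl-4-(prop-1-en-2-yl)-1,3-dioxolane | C=C(C)[C@H]1COC(C)(C)O1 | intermediate
4 | (2S)-3-methylbut-3-ene-1,2-diol | C=C(C)[C@H](O)CO | intermediate
5 | (2S)-2-hydroxy-3-methylbut-3-en-1-yl trifluoromethanesulfonate | C=C(C)[C@H](O)COS(=O)(=O)C(F)(F)F | intermediate
6 | (2S)-2-(tert-butyldimethylsilyloxy)-3-methylbut-3-en-1-yl trifluoromethanesulfonate | C=C(C)[C@H](O[Si](C)(C)C(C)(C)C)COS(=O)(=O)C(F)(F)F | intermediate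
7 | 2-chloro-1,1-dimethoxyethane (chloroacetaldehyde dimethyl acetal) | COC(CCl)OC | starting material
8 | lithium methoxyacetylide | [Li]C#COC | intermediate
9 | tert-butyl{[(3R)-6-methoxy-2-methylhex-1-en-5-yn-3-yl]oxy}dimethylsilane | C=C(C)[C@H](O[Si](C)(C)C(C)(C)C)CC#COC | intermediate
10 | 2-[(2R)-2-(tert-butyldimethylsilyloxy)-3-methylbut-3-enyl]-3-methoxycyclobut-2-en-1-one | C=C(C)[C@H](O[Si](C)(C)C(C)(C)C)CC1=C(OC)CC1=O | intermediate
11 | 1-bromo-3-methylbut-2-ene (prenyl bromide) | CC(C)=CCBr | starting material
12 | 5-methylhex-4-en-1-yne | CC(C)=CCC#C | intermediate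
13 | lithium 5-methylhex-4-en-1-yn-1-ide | [Li]C#CCC=C(C)C | intermediate
14 | lithium 5-methylhex-4-en-1-yn-1-olate | [Li]OC#CCC=C(C)C | intermediate
15 | 5-methyl-1-(triisopropylsilyloxy)hex-4-en-1-yne | CC(C)=CCC#CO[Si](C(C)C)(C(C)C)C(C)C | intermediate
16 | 2-[(2R)-2-(tert-butyldimethylsilyloxy)-3-methylbut-3-enyl]-3-methoxybuta-1,3-dien-1-one (vinylketene) | C=C(C)[C@H](O[Si](C)(C)C(C)(C)C)CC(=C=O)C(OC)=C | intermediate
17 | 4-[(2R)-2-(tert-butyldimethylsilyloxy)-3-methylbut-3-enyl]-4-(1-methoxyethenyl)-2-(3-methylbut-2-enyl)-3-(triisopropylsilyloxy)cyclobut-2-en-1-one (either configuration at C4) | C=C(C)[C@H](O[Si](C)(C)C(C)(C)C)CC1(C(OC)=C)C(=O)C(CC=C(C)C)=C1O[Si](C(C)C)(C(C)C)C(C)C | intermediate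
18 | (3E)-4-[(2R)-2-(tert-butyldimethylsilyloxy)-3-methylbut-3-enyl]-5-methoxy-2-(3-methylbut-2-enyl)-3-(triisopropylsilyloxy)hexa-1,3,5-trien-1-one (methoxyvinyl group cis to the ketene carbon) | C=C(C)[C@H](O[Si](C)(C)C(C)(C)C)C/C(C(OC)=C)=C(\O[Si](C(C)C)(C(C)C)C(C)C)C(CC=C(C)C)=C=O | intermediate
19 | 4-[(2R)-2-(tert-butyldimethylsilyloxy)-3-methylbut-3-enyl]-5-methoxy-2-(3-methylbut-2-enyl)-3-(triisopropylsilyloxy)cyclohexa-2,4-dien-1-one | C=C(C)[C@H](O[Si](C)(C)C(C)(C)C)CC1=C(OC)CC(=O)C(CC=C(C)C)=C1O[Si](C(C)C)(C(C)C)C(C)C | intermediate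
20 | 4-[(2R)-2-(tert-butyldimethylsilyloxy)-3-methylbut-3-enyl]-5-methoxy-2-(3-methylbut-2-enyl)-3-(triisopropylsilyloxy)phenol | C=C(C)[C@H](O[Si](C)(C)C(C)(C)C)Cc1c(OC)cc(O)c(CC=C(C)C)c1O[Si](C(C)C)(C(C)C)C(C)C | intermediate
21 | 2-bromo-4-[(2R)-2-(tert-butyldimethylsilyloxy)-3-methylbut-3-enyl]-3-methoxy-6-(3-methylbut-2-enyl)-5-(triisopropylsilyloxy)phenol | C=C(C)[C@H](O[Si](C)(C)C(C)(C)C)Cc1c(OC)c(Br)c(O)c(CC=C(C)C)c1O[Si](C(C)C)(C(C)C)C(C)C | intermediate
22 | 3,4-dihydroxyphenylacetic acid | OC(=O)Cc1ccc(O)c(O)c1 | starting material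
23 | tert-butyldimethylsilyl [3,4-bis(tert-butyldimethylsilyloxy)phenyl]acetate | CC(C)(C)[Si](C)(C)OC(=O)Cc1ccc(O[Si](C)(C)C(C)(C)C)c(O[Si](C)(C)C(C)(C)C)c1 | intermediate
24 | [3,4-bis(tert-butyldimethylsilyloxy)phenyl]acetic acid | OC(=O)Cc1ccc(O[Si](C)(C)C(C)(C)C)c(O[Si](C)(C)C(C)(C)C)c1 | intermediate
25 | 2-[3,4-bis(tert-butyldimethylsilyloxy)phenyl]-1-(imidazol-1-yl)ethan-1-one | O=C(Cc1ccc(O[Si](C)(C)C(C)(C)C)c(O[Si](C)(C)C(C)(C)C)c1)n1ccnc1 | intermediate
26 | 2-[3,4-bis(tert-butyldimethylsilyloxy)phenyl]-N-methoxy-N-methylacetamide | CON(C)C(=O)Cc1ccc(O[Si](C)(C)C(C)(C)C)c(O[Si](C)(C)C(C)(C)C)c1 | intermediate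
27 | lithium 2-lithio-4-[(2R)-2-(tert-butyldimethylsilyloxy)-3-methylbut-3-enyl]-3-methoxy-6-(3-methylbut-2-enyl)-5-(triisopropylsilyloxy)phenolate | C=C(C)[C@H](O[Si](C)(C)C(C)(C)C)Cc1c(OC)c([Li])c(O[Li])c(CC=C(C)C)c1O[Si](C(C)C)(C(C)C)C(C)C | intermediate
28 | 2-[3,4-bis(tert-butyldimethylsilyloxy)phenyl]-1-{2-hydroxy-6-methoxy-5-[(2R)-2-(tert-butyldimethylsilyloxy)-3-methylbut-3-enyl]-3-(3-methylbut-2-enyl)-4-(triisopropylsilyloxy)phenyl}ethan-1-one | C=C(C)[C@H](O[Si](C)(C)C(C)(C)C)Cc1c(OC)c(C(=O)Cc2ccc(O[Si](C)(C)C(C)(C)C)c(O[Si](C)(C)C(C)(C)C)c2)c(O)c(CC=C(C)C)c1O[Si](C(C)C)(C(C)C)C(C)C | intermediate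
29 | 2-[3,4-bis(tert-butyldimethylsilyloxy)phenyl]-3-(dimethylamino)-1-{2-hydroxy-6-methoxy-5-[(2R)-2-(tert-butyldimethylsilyloxy)-3-methylbut-3-enyl]-3-(3-methylbut-2-enyl)-4-(triisopropylsilyloxy)phenyl}prop-2-en-1-one | C=C(C)[C@H](O[Si](C)(C)C(C)(C)C)Cc1c(OC)c(C(=O)C(=CN(C)C)c2ccc(O[Si](C)(C)C(C)(C)C)c(O[Si](C)(C)C(C)(C)C)c2)c(O)c(CC=C(C)C)c1O[Si](C(C)C)(C(C)C)C(C)C | intermediate
30 | 3-[3,4-bis(tert-butyldimethylsilyloxy)phenyl]-6-[(2R)-2-(tert-butyldimethylsilyloxy)-3-methylbut-3-enyl]-5-methoxy-8-(3-methylbut-2-enyl)-7-(triisopropylsilyloxy)-4H-chromen-4-one | C=C(C)[C@H](O[Si](C)(C)C(C)(C)C)Cc1c(O[Si](C(C)C)(C(C)C)C(C)C)c(CC=C(C)C)c2occ(-c3ccc(O[Si](C)(C)C(C)(C)C)c(O[Si](C)(C)C(C)(C)C)c3)c(=O)c2c1OC | intermediate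
31 | 3-[3,4-bis(tert-butyldimethylsilyloxy)phenyl]-6-[(2R)-2-(tert-butyldimethylsilyloxy)-3-methylbut-3-enyl]-5-hydroxy-8-(3-methylbut-2-enyl)-7-(triisopropylsilyloxy)-4H-chromen-4-one | C=C(C)[C@H](O[Si](C)(C)C(C)(C)C)Cc1c(O[Si](C(C)C)(C(C)C)C(C)C)c(CC=C(C)C)c2occ(-c3ccc(O[Si](C)(C)C(C)(C)C)c(O[Si](C)(C)C(C)(C)C)c3)c(=O)c2c1O | intermediate
32 | 3-(3,4-dihydroxyphenyl)-5,7-dihydroxy-6-[(2R)-2-hydroxy-3-methylbut-3-enyl]-8-(3-methylbut-2-enyl)-4H-chromen-4-one | C=C(C)[C@H](O)Cc1c(O)c(CC=C(C)C)c2occ(-c3ccc(O)c(O)c3)c(=O)c2c1O | target

## Step count and least certain steps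

Total step count: 16 steps (steps 1–6 to the cyclobutenone, 7–8 to the siloxyalkyne, 11–12 to the ring B amide, key step 9, then 10 and 13–16).

Longest linear sequence: 12 steps (1, 2, 3, 4, 5, 6, 9, 10, 13, 14, 15, 16), from 1 to 32.

Step 9 (key step). The methoxy group donates into the enone of 10 and should raise the barrier to the first electrocyclic opening, so the temperature required may approach the point where the siloxyalkyne and the silyl ethers begin to degrade. The vinylketene may also be diverted by intramolecular [2+2] addition to the isopropenyl group or by acylation of phenol already formed. The fallback makes the same vinylketene at room temperature by a photochemical Wolff rearrangement; it sets out from 6 and returns at 20.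
- The lithium enolate of 3-methoxybut-3-en-2-one (LiN(iPr)2, THF, −78 °C) would be C-alkylated by 6 to give (6R)-6-(tert-butyldimethylsilyloxy)-2-methoxy-7-methylocta-1,7-dien-3-one F1.
- LiN(SiMe3)2 and 2,2,2-trifluoroethyl trifluoroacetate would give (6R)-6-(tert-butyldimethylsilyloxy)-2-methoxy-7-methyl-4-(trifluoroacetyl)octa-1,7-dien-3-one F2.
- Methanesulfonyl azide with Et3N would convert this by detrifluoroacetylative diazo transfer into (6R)-6-(tert-butyldimethylsilyloxy)-4-diazo-2-methoxy-7-methylocta-1,7-dien-3-one F3.
- Irradiation of F3 with 15 (Pyrex-filtered mercury lamp, 1,2-dichloroethane, rt) should give 16 by migration of the methoxyvinyl group; warming to 80 °C should then carry the sequence through to 20.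

Step 13. Proton transfer from the acidic benzylic CH2 of 26 to the hindered, aggregated aryllithium 27 may compete with addition and would return the debrominated arene, or the addition may simply be slow. The fallback attaches ring B by cross-coupling; it sets out from 21 and returns at 30.
- 27, generated from 21 as in step 13, would be quenched with the smaller and far less acidic N-methoxy-N-methylacetamide to give 1-{2-hydroxy-6-methoxy-5-[(2R)-2-(tert-butyldimethylsilyloxy)-3-methylbut-3-enyl]-3-(3-methylbut-2-enyl)-4-(triisopropylsilyloxy)phenyl}ethan-1-one F4.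
- Me2NCH(OMe)2 (toluene, 80 °C) would give (E)-3-(dimethylamino)-1-{2-hydroxy-6-methoxy-5-[(2R)-2-(tert-butyldimethylsilyloxy)-3-methylbut-3-enyl]-3-(3-methylbut-2-enyl)-4-(triisopropylsilyloxy)phenyl}prop-2-en-1-one F5.
- I2 in CHCl3–pyridine would cyclise and iodinate it to 6-[(2R)-2-(tert-butyldimethylsilyloxy)-3-methylbut-3-enyl]-3-iodo-5-methoxy-8-(3-methylbut-2-enyl)-7-(triisopropylsilyloxy)-4H-chromen-4-one F6.
- Suzuki coupling with commercial 4-(4,4,5,5-tetramethyl-1,3,2-dioxaborolan-2-yl)benzene-1,2-diol (Pd(PPh3)4, aqueous Na2CO3, DME, 70 °C, degassed) would give 3-(3,4-dihydroxyphenyl)-6-[(2R)-2-(tert-butyldimethylsilyloxy)-3-methylbut-3-enyl]-5-methoxy-8-(3-methylbut-2-enyl)-7-(triisopropylsilyloxy)-4H-chromen-4-one F7.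
- TBSCl and imidazole in DMF would silylate the catechol to give 30.

Step 5. Substitution at a β-silyloxy, β-branched carbon is slow, so E2 elimination of the triflate, attack by Et2NH or LiOMe, or thermal decay of the triflate may compete. The fallback replaces the sulfonate displacement by an epoxide opening; it sets out from 4 and returns at 9.
- Hydroxy triflate 5, formed from 4 as in step 4, would be treated with DBU instead of the silyl triflate to close (2S)-2-(prop-1-en-2-yl)oxirane F8, isolated by distillation.
- 8 in THF–DMPU without a Lewis acid (so that the allylic carbon is not activated) would open F8 at the unsubstituted ring carbon to give (3R)-6-methoxy-2-methylhex-1-en-5-yn-3-ol F9.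
- TBSCl and imidazole would convert F9 into 9.

Step 6. Dimerisation or polymerisation of ketene may outpace the cycloaddition, and traces of acid in the gas stream may hydrolyse the ynol ether. The fallback uses a ketene generated in solution and removes the extra atoms afterwards; it sets out from 9 and returns at 10.
- Dichloroketene (Cl3CCOCl, Zn(Cu), Et2O–DME) would add to 9 with the same regiochemistry to give 4,4-dichloro-2-[(2R)-2-(tert-butyldimethylsilyloxy)-3-methylbut-3-enyl]-3-methoxycyclobut-2-en-1-one F10.
- Zn, AcOH and TMEDA in EtOH at 0 °C would remove both chlorines to give 10.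

Step 2. Elimination may partly take the ring C–H (giving an enol ether) or substitution may give the tertiary chloride, since the chlorosulfite has more than one pathway open. The fallback builds the alkene by carbonyl olefination; it sets out from 1 and returns at 3.
- MeNHOMe·HCl and i-PrMgCl would convert 1 into (4R)-N-methoxy-N,2,2-trimethyl-1,3-dioxolane-4-carboxamide F11.
- MeMgBr would give 1-[(4R)-2,2-dimethyl-1,3-dioxolan-4-yl]ethan-1-one F12.
- Wittig methylenation (Ph3P=CH2 from Ph3PCH3Br and KN(SiMe3)2, THF, −78 → 0 °C, short contact time to avoid enolisation) would give 3.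

## Further compounds

F1 | step 9 | (6R)-6-(tert-butyldimethylsilyloxy)-2-methoxy-7-methylocta-1,7-dien-3-one | C=C(C)[C@H](O[Si](C)(C)C(C)(C)C)CCC(=O)C(OC)=C
F2 | step 9 | (6R)-6-(tert-butyldimethylsilyloxy)-2-methoxy-7-methyl-4-(trifluoroacetyl)octa-1,7-dien-3-one (either configuration at C4) | C=C(C)[C@H](O[Si](C)(C)C(C)(C)C)CC(C(=O)C(F)(F)F)C(=O)C(OC)=C
F3 | step 9 | (6R)-6-(tert-butyldimethylsilyloxy)-4-diazo-2-methoxy-7-methylocta-1,7-dien-3-one | C=C(C)[C@H](O[Si](C)(C)C(C)(C)C)CC(=[N+]=[N-])C(=O)C(OC)=C
F4 | step 13 | 1-{2-hydroxy-6-methoxy-5-[(2R)-2-(tert-butyldimethylsilyloxy)-3-methylbut-3-enyl]-3-(3-methylbut-2-enyl)-4-(triisopropylsilyloxy)phenyl}ethan-1-one | C=C(C)[C@H](O[Si](C)(C)C(C)(C)C)Cc1c(OC)c(C(C)=O)c(O)c(CC=C(C)C)c1O[Si](C(C)C)(C(C)C)C(C)C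
F5 | step 13 | (E)-3-(dimethylamino)-1-{2-hydroxy-6-methoxy-5-[(2R)-2-(tert-butyldimethylsilyloxy)-3-methylbut-3-enyl]-3-(3-methylbut-2-enyl)-4-(triisopropylsilyloxy)phenyl}prop-2-en-1-one | C=C(C)[C@H](O[Si](C)(C)C(C)(C)C)Cc1c(OC)c(C(=O)/C=C/N(C)C)c(O)c(CC=C(C)C)c1O[Si](C(C)C)(C(C)C)C(C)C
F6 | step 13 | 6-[(2R)-2-(tert-butyldimethylsilyloxy)-3-methylbut-3-enyl]-3-iodo-5-methoxy-8-(3-methylbut-2-enyl)-7-(triisopropylsilyloxy)-4H-chromen-4-one | C=C(C)[C@H](O[Si](C)(C)C(C)(C)C)Cc1c(O[Si](C(C)C)(C(C)C)C(C)C)c(CC=C(C)C)c2occ(I)c(=O)c2c1OC
F7 | step 13 | 3-(3,4-dihydroxyphenyl)-6-[(2R)-2-(tert-butyldimethylsilyloxy)-3-methylbut-3-enyl]-5-methoxy-8-(3-methylbut-2-enyl)-7-(triisopropylsilyloxy)-4H-chromen-4-one | C=C(C)[C@H](O[Si](C)(C)C(C)(C)C)Cc1c(O[Si](C(C)C)(C(C)C)C(C)C)c(CC=C(C)C)c2occ(-c3ccc(O)c(O)c3)c(=O)c2c1OC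
F8 | step 5 | (2S)-2-(prop-1-en-2-yl)oxirane | C=C(C)[C@H]1CO1
F9 | step 5 | (3R)-6-methoxy-2-methylhex-1-en-5-yn-3-ol | C=C(C)[C@H](O)CC#COC
F10 | step 6 | 4,4-dichloro-2-[(2R)-2-(tert-butyldimethylsilyloxy)-3-methylbut-3-enyl]-3-methoxycyclobut-2-en-1-one | C=C(C)[C@H](O[Si](C)(C)C(C)(C)C)CC1=C(OC)C(Cl)(Cl)C1=O
F11 | step 2 | (4R)-N-methoxy-N,2,2-trimethyl-1,3-dioxolane-4-carboxamide | CON(C)C(=O)[C@H]1COC(C)(C)O1
F12 | step 2 | 1-[(4R)-2,2-dimethyl-1,3-dioxolan-4-yl]ethan-1-one | CC(=O)[C@H]1COC(C)(C)O1
A1 | alternative 1 | 6-[(E)-4-hydroxy-3-methylbut-2-enyl]-8-(3-methylbut-2-enyl)-5,7,3',4'-tetrakis(methoxymethoxy)isoflavone | OC/C(C)=C/Cc1c(OCOC)c(CC=C(C)C)c2occ(-c3ccc(OCOC)c(OCOC)c3)c(=O)c2c1OCOC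
A2 | alternative 1 | 6-{[(2R,3R)-3-(hydroxymethyl)-3-methyloxiran-2-yl]methyl}-8-(3-methylbut-2-enyl)-5,7,3',4'-tetrakis(methoxymethoxy)isoflavone | OC[C@@]1(C)O[C@@H]1Cc1c(OCOC)c(CC=C(C)C)c2occ(-c3ccc(OCOC)c(OCOC)c3)c(=O)c2c1OCOC
A3 | alternative 2 | methyl 5-[3,4-bis(methoxymethoxy)phenyl]-2-(4-methylpent-3-enyl)-4-oxo-4H-pyran-3-carboxylate | COC(=O)c1c(CCC=C(C)C)occ(-c2ccc(OCOC)c(OCOC)c2)c1=O
A4 | alternative 2 | methyl (R)-4-(tert-butyldimethylsilyloxy)-5-methylhex-5-enoate | C=C(C)[C@H](O[Si](C)(C)C(C)(C)C)CCC(=O)OC
A5 | alternative 2 | 5,7-dihydroxy-6-[(R)-2-(tert-butyldimethylsilyloxy)-3-methylbut-3-enyl]-8-(3-methylbut-2-enyl)-3',4'-bis(methoxymethoxy)isoflavone | C=C(C)[C@H](O[Si](C)(C)C(C)(C)C)Cc1c(O)c(CC=C(C)C)c2occ(-c3ccc(OCOC)c(OCOC)c3)c(=O)c2c1O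
A6 | alternative 3 | 3-[(R)-2-(tert-butyldimethylsilyloxy)-3-methylbut-3-enyl]-2,4-bis(methoxymethoxy)-5-(3-methylbut-2-enyl)-6-(trimethylsilyl)phenyl trifluoromethanesulfonate | C=C(C)[C@H](O[Si](C)(C)C(C)(C)C)Cc1c(OCOC)c(CC=C(C)C)c([Si](C)(C)C)c(OS(=O)(=O)C(F)(F)F)c1OCOC
A7 | alternative 3 | methyl 2-[3,4-bis(methoxymethoxy)phenyl]-3-oxopropanoate | COC(=O)C(C=O)c1ccc(OCOC)c(OCOC)c1
A8 | alternative 3 | 6-[(R)-2-(tert-butyldimethylsilyloxy)-3-methylbut-3-enyl]-8-(3-methylbut-2-enyl)-5,7,3',4'-tetrakis(methoxymethoxy)isoflavone | C=C(C)[C@H](O[Si](C)(C)C(C)(C)C)Cc1c(OCOC)c(CC=C(C)C)c2occ(-c3ccc(OCOC)c(OCOC)c3)c(=O)c2c1OCOC
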